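**Retrosynthetic overview**
1. Target ⇐ Z-selective enyne cross-metathesis, then desilylation, of a C6-allyl oxocane.
2. Oxocane ⇐ key C6–O bond: the ether oxygen of a 2,5-cis tetrahydrofuran (ring B) displaces a C6 triflate to give a 5/5 bicyclic oxonium ion (ring A + ring B), which chloride opens at the ring-fusion carbon C9 (C6 and C9 both inverted).
3. Tetrahydrofuran chlorohydrin ⇐ organocatalytic α-chlorination (C7) and allylboration (C6) of a tetrahydrofuran-propanal.
4. Ring B ⇐ Grignard addition and ionic hydrogenation (C9) of a γ-lactone that was α-hydroxylated trans to its side chain (C10).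
5. γ-Lactone ⇐ catalytic asymmetric bromolactonization of (Z)-hept-4-enoic acid (C12–O, C13–Br). Ring order: γ-lactone, ring B tetrahydrofuran, transient ring A, oxocane.

Numbering: C1 to C15 are the chain carbons of the target (C1 alkyne CH; ring oxygen on C6 and C12; C15 methyl).
Assumption: 1, 8, 17 and 25 are bought (1 is otherwise one Pinnick oxidation from (Z)-hept-4-enal); the senses of induction of the chiral catalysts and of 17 are those reported for close analogues, and the antipode is used if a sense proves opposite.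

**Step 1**
Reactants: 1 (Z)-hept-4-enoic acid; 2 2,4,4,6-tetrabromocyclohexa-2,5-dien-1-one (TBCO)
Product: 3 (5R)-5-[(1R)-1-bromopropyl]oxolan-2-one
Conditions: Martin BINOL-amidine bifunctional organocatalyst (10 mol %), 2, PhMe–CH2Cl2 2:1, −50 °C
Reagents that add atoms: TBCO, O=C1C(Br)=CC(Br)(Br)C=C1Br
Why: Catalyst-controlled 5-exo bromolactonization (asymmetric halolactonization) in which the bound carboxylate opens the bromonium ion anti, so the Z alkene gives the threo C12–O/C13–Br pair and the catalyst fixes it as 12R,13R.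

**Step 2**
Reactants: 3; 4 2-(benzenesulfonyl)-3-phenyloxaziridine (Davis oxaziridine); 5 chlorotriethylsilane
Product: 7 (3S,5R)-5-[(1R)-1-bromopropyl]-3-(triethylsilyloxy)oxolan-2-one, via hydroxy lactone 6 (not isolated)
Conditions: NaN(SiMe3)2, THF, −78 °C; 4; then 5, −78 → 0 °C
Reagents that add atoms: Davis oxaziridine, O=S(=O)(c1ccccc1)N1OC1c1ccccc1; chlorotriethylsilane, CC[Si](Cl)(CC)CC
Why: Davis enolate hydroxylation in which the oxaziridine approaches the sodium enolate anti to the C12 side chain, giving the 3,5-trans (10S) alkoxide, which is silylated in the same flask.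

**Step 3**
Reactants: 7; 8 but-3-enylmagnesium bromide (CH2=CHCH2CH2MgBr)
Product: 11 (2R,3S,5R)-2-(but-3-enyl)-5-[(1R)-1-bromopropyl]oxolan-3-ol, via hemiketal 9 (not isolated), via silyl ether 10 (not isolated)
Conditions: 8 (Et2O solution), CH2Cl2, −78 °C; then Et3SiH, BF3·OEt2, −78 → −20 °C; then HCl, MeOH, 23 °C
Reagents that add atoms: but-3-enylmagnesium bromide, C=CCC[Mg]Br
Why: Grignard addition to the lactone followed by Kishi-type ionic hydrogenation, in which hydride adds to the five-membered oxocarbenium ion on the inside face (cis to the C10 silyloxy group, anti to the C12 side chain) and so sets C9 as R with the butenyl chain 2,3-trans and 2,5-cis, before acidic methanol removes the silyl group.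

**Step 4**
Reactants: 11; 12 acetic anhydride
Product: 13 (2R,3S,5R)-2-(but-3-enyl)-5-[(1R)-1-bromopropyl]oxolan-3-yl acetate
Conditions: Ac2O, pyridine, DMAP (cat.), CH2Cl2, 0 → 23 °C
Reagents that add atoms: acetic anhydride, CC(=O)OC(C)=O
Why: DMAP-catalysed acetylation of the only free hydroxyl, which touches no stereocentre.

**Step 5**
Reactants: 13; 14 ozone
Product: 15 (2R,3S,5R)-5-[(1R)-1-bromopropyl]-2-(3-oxopropyl)oxolan-3-yl acetate
Conditions: O3, CH2Cl2, −78 °C; then PPh3, −78 → 23 °C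
Reagents that add atoms: ozone, [O-][O+]=O
Why: Ozonolysis with reductive work-up cleaves the only alkene to the C6 aldehyde.

**Step 6**
Reactants: 15; 16 N-chlorosuccinimide; 17 (+)-B-allyldiisopinocampheylborane
Product: 19 (2R,3S,5R)-5-[(1R)-1-bromopropyl]-2-[(2S,3R)-2-chloro-3-hydroxyhex-5-enyl]oxolan-3-yl acetate, via α-chloro aldehyde 18 (not isolated)
Conditions: (2R,5R)-2,5-diphenylpyrrolidine (10 mol %), 16, CH2Cl2, 0 °C; pentane, −78 °C, cannula filtration onto 17 in Et2O, −78 °C; then HOCH2CH2NH2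
Reagents that add atoms: N-chlorosuccinimide, O=C1CCC(=O)N1Cl; (+)-B-allyldiisopinocampheylborane, C=CCB([C@H]1C[C@H]2C[C@@H]([C@@H]1C)C2(C)C)[C@H]1C[C@H]2C[C@@H]([C@@H]1C)C2(C)C
Why: Enamine-catalysed α-chlorination (Jørgensen) sets C7 as S under catalyst control, and Brown allylboration of the crude α-chloro aldehyde sets C6 as R in the Cornforth-matched sense (anti chlorohydrin).

**Step 7**
Reactants: 19; 20 tetrabutylammonium chloride
Product: 24 (2R,4S,5S,7S,8S)-2-[(1R)-1-bromopropyl]-5,7-dichloro-8-(prop-2-enyl)oxocan-4-yl acetate, via triflate 21 (not isolated), via oxonium triflate 22 (not isolated), via acetoxonium triflate 23 (not isolated)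
Conditions: Tf2O, 2,6-di-tert-butyl-4-methylpyridine, CH2Cl2, −78 → −40 °C; then 20, −78 → −20 °C
Reagents that add atoms: tetrabutylammonium chloride, CCCC[N+](CCCC)(CCCC)CCCC.[Cl-]
Why: Proposed new method: the ring-B ether oxygen displaces the C6 triflate (5-exo-tet neighbouring-ether participation, inversion at C6, forming the C6–O bond of the oxocane) to give the 1-oxoniabicyclo[3.3.0]octane 22, the C10 acetate (the only internal nucleophile that can reach the ring-fusion carbon) caps C9 as the acetoxonium ion 23, and the chloride ion-paired to 23 next to C9 is delivered to C9 as the transannular ether oxygen re-forms 22, so the net event is chloride opening of 22 at C9 with inversion (9R to 9S) and the acetate returned intact to O10; the closest known reactions are the BDSB-induced ring-expanding bromoetherifications of tetrahydrofurans terminated by an internal carbonyl nucleophile and chloride trapping of Laurencia-type oxonium ions.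

**Step 8**
Reactants: 25 ethynyl(triisopropyl)silane; 26 vinyl bromide
Product: 27 but-3-en-1-ynyl(triisopropyl)silane
Conditions: PdCl2(PPh3)2 (2 mol %), CuI (4 mol %), i-Pr2NH, THF, 0 → 23 °C
Reagents that add atoms: vinyl bromide, C=CBr
Why: Sonogashira coupling of a terminal alkyne with a vinyl halide, which creates no stereocentre.

**Step 9**
Reactants: 24; 27
Product: 28 (2R,4S,5S,7S,8S)-2-[(1R)-1-bromopropyl]-5,7-dichloro-8-[(2Z)-5-(triisopropylsilyl)pent-2-en-4-ynyl]oxocan-4-yl acetate
Conditions: 27 (5 equiv), second-generation Grubbs catalyst RuCl2(=CHPh)(H2IMes)(PCy3) (10 mol %), CH2Cl2, 40 °C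
Reagents that add atoms: but-3-en-1-ynyl(triisopropyl)silane, C=CC#C[Si](C(C)C)(C(C)C)C(C)C
Why: Cross-metathesis of a terminal alkene with a conjugated silyl enyne, which is kinetically Z-selective (Lee enyne cross-metathesis), builds the (3Z)-enyne without touching the halides or the acetate.

**Step 10**
Reactants: 28
Product: 29 (2R,4S,5S,7S,8S)-2-[(1R)-1-bromopropyl]-5,7-dichloro-8-[(2Z)-pent-2-en-4-ynyl]oxocan-4-yl acetate (CNP0251465.2)
Conditions: Bu4NF, AcOH, THF, 0 °C
Reagents that add atoms: none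
Why: Fluoride desilylation of the alkynylsilane, buffered with acetic acid so that the C10 acetate and the secondary halides survive.

**Compound list**
1 | (Z)-hept-4-enoic acid | CC/C=C\CCC(=O)O | starting material
2 | 2,4,4,6-tetrabromocyclohexa-2,5-dien-1-one (TBCO) | O=C1C(Br)=CC(Br)(Br)C=C1Br | starting material
3 | (5R)-5-[(1R)-1-bromopropyl]oxolan-2-one | CC[C@@H](Br)[C@H]1CCC(=O)O1 | intermediate
4 | 2-(benzenesulfonyl)-3-phenyloxaziridine | O=S(=O)(c1ccccc1)N1OC1c1ccccc1 | starting material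
5 | chlorotriethylsilane | CC[Si](Cl)(CC)CC | starting material
6 | (3S,5R)-5-[(1R)-1-bromopropyl]-3-hydroxyoxolan-2-one (formed as its sodium alkoxide) | CC[C@@H](Br)[C@H]1C[C@H](O)C(=O)O1 | intermediate
7 | (3S,5R)-5-[(1R)-1-bromopropyl]-3-(triethylsilyloxy)oxolan-2-one | CC[C@@H](Br)[C@H]1C[C@H](O[Si](CC)(CC)CC)C(=O)O1 | intermediate
8 | but-3-enylmagnesium bromide | C=CCC[Mg]Br | starting material
9 | (3S,5R)-2-(but-3-enyl)-5-[(1R)-1-bromopropyl]-3-(triethylsilyloxy)oxolan-2-ol (hemiketal, both C2 epimers, formed as its magnesium salt) | CC[C@@H](Br)[C@H]1C[C@H](O[Si](CC)(CC)CC)C(O)(CCC=C)O1 | intermediate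
10 | [(2R,3S,5R)-2-(but-3-enyl)-5-[(1R)-1-bromopropyl]oxolan-3-yl]oxy-triethylsilane | CC[C@@H](Br)[C@H]1C[C@H](O[Si](CC)(CC)CC)[C@@H](CCC=C)O1 | intermediate
11 | (2R,3S,5R)-2-(but-3-enyl)-5-[(1R)-1-bromopropyl]oxolan-3-ol | CC[C@@H](Br)[C@H]1C[C@H](O)[C@@H](CCC=C)O1 | intermediate
12 | acetic anhydride | CC(=O)OC(C)=O | starting material
13 | (2R,3S,5R)-2-(but-3-enyl)-5-[(1R)-1-bromopropyl]oxolan-3-yl acetate | CC[C@@H](Br)[C@H]1C[C@H](OC(C)=O)[C@@H](CCC=C)O1 | intermediate
14 | ozone | [O-][O+]=O | starting material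
15 | (2R,3S,5R)-5-[(1R)-1-bromopropyl]-2-(3-oxopropyl)oxolan-3-yl acetate | CC[C@@H](Br)[C@H]1C[C@H](OC(C)=O)[C@@H](CCC=O)O1 | intermediate
16 | N-chlorosuccinimide | O=C1CCC(=O)N1Cl | starting material
17 | (+)-B-allyldiisopinocampheylborane | C=CCB([C@H]1C[C@H]2C[C@@H]([C@@H]1C)C2(C)C)[C@H]1C[C@H]2C[C@@H]([C@@H]1C)C2(C)C | starting material
18 | (2R,3S,5R)-5-[(1R)-1-bromopropyl]-2-[(2S)-2-chloro-3-oxopropyl]oxolan-3-yl acetate | CC[C@@H](Br)[C@H]1C[C@H](OC(C)=O)[C@@H](C[C@H](Cl)C=O)O1 | intermediate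
19 | (2R,3S,5R)-5-[(1R)-1-bromopropyl]-2-[(2S,3R)-2-chloro-3-hydroxyhex-5-enyl]oxolan-3-yl acetate | CC[C@@H](Br)[C@H]1C[C@H](OC(C)=O)[C@@H](C[C@H](Cl)[C@H](O)CC=C)O1 | intermediate
20 | tetrabutylammonium chloride | CCCC[N+](CCCC)(CCCC)CCCC.[Cl-] | starting material
21 | C6 triflate of 19 (6R) | CC[C@@H](Br)[C@H]1C[C@H](OC(C)=O)[C@@H](C[C@H](Cl)[C@H](OS(=O)(=O)C(F)(F)F)CC=C)O1 | intermediate
22 | bicyclic oxonium triflate (O+ on C6, C9 and C12; ring A = O, C6–C9; ring B = O, C9–C12; allyl on C6, Cl on C7, OAc on C10, (1R)-1-bromopropyl on C12) | CC[C@@H](Br)[C@H]1C[C@H](OC(C)=O)[C@H]2C[C@H](Cl)[C@H](CC=C)[O+]12.[O-]S(=O)(=O)C(F)(F)F | intermediate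
23 | acetoxonium triflate (oxocane with a 2-methyl-1,3-dioxolan-2-ylium ring trans-fused at C9–C10) | CC[C@@H](Br)[C@H]1C[C@@H]2[O+]=C(C)O[C@H]2C[C@H](Cl)[C@H](CC=C)O1.[O-]S(=O)(=O)C(F)(F)F | intermediate
24 | (2R,4S,5S,7S,8S)-2-[(1R)-1-bromopropyl]-5,7-dichloro-8-(prop-2-enyl)oxocan-4-yl acetate | CC[C@@H](Br)[C@H]1C[C@H](OC(C)=O)[C@@H](Cl)C[C@H](Cl)[C@H](CC=C)O1 | intermediate
25 | ethynyl(triisopropyl)silane | C#C[Si](C(C)C)(C(C)C)C(C)C | starting material
26 | vinyl bromide | C=CBr | starting material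
27 | but-3-en-1-ynyl(triisopropyl)silane | C=CC#C[Si](C(C)C)(C(C)C)C(C)C | intermediate
28 | (2R,4S,5S,7S,8S)-2-[(1R)-1-bromopropyl]-5,7-dichloro-8-[(2Z)-5-(triisopropylsilyl)pent-2-en-4-ynyl]oxocan-4-yl acetate | CC[C@@H](Br)[C@H]1C[C@H](OC(C)=O)[C@@H](Cl)C[C@H](Cl)[C@H](C/C=C\C#C[Si](C(C)C)(C(C)C)C(C)C)O1 | intermediate
29 | (2R,4S,5S,7S,8S)-2-[(1R)-1-bromopropyl]-5,7-dichloro-8-[(2Z)-pent-2-en-4-ynyl]oxocan-4-yl acetate = (3Z,6S,7S,9S,10S,12R,13R) target | C#C/C=C\C[C@@H]1O[C@@H]([C@H](Br)CC)C[C@H](OC(C)=O)[C@@H](Cl)C[C@@H]1Cl | target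

**Totals**
Total steps: 10. Longest linear sequence: 9 (steps 1–7, 9, 10); step 8 is a one-step side branch.

**Three steps most likely to fail**

1. Step 7 (the proposed new ring expansion). The main hazards are:
   - chloride attacking acetoxonium 23 directly at C9 or C10, giving the C9 epimer or the 10-chloro-9-acetate;
   - chloride attacking oxonium 22 at C6 or C12, returning tetrahydrofurans;
   - the C13 bromide ionising the C12–O bond to a bromonium ion.

   Fallback with known chemistry, setting out from 19 and coming back at 24: run the triflation as in step 7 but add no chloride, so that the sequence stops at the acetate-capped ion 23 (internal-nucleophile termination as in the BDSB ring expansions). Quench with aqueous NaHCO3, which hydrolyses the 1,3-dioxolan-2-ylium ion (Woodward–Prévost-type) to the C9 alcohol F1 and its acyl-migrated isomer, the C10 alcohol F2. F2 is separated, re-equilibrated with F1 over imidazole and recycled. F1 is then treated with SOCl2 in Et2O without base: the chlorosulfite ionises with participation of the transannular ether oxygen, and chloride returns to C9 with retention to give 24.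

2. Step 6 (one-flask α-chlorination and allylboration). The α-chloro aldehyde 18 can racemise or the allylborane can be consumed by succinimide, lowering the diastereomer ratio. Fallback setting out from 18 and coming back at 19: Barbier allylation (allyl bromide, Zn, THF/aqueous NH4Cl) gives 19 mixed with its C6 epimer F3. The mixture is oxidised with Dess–Martin periodinane (NaHCO3 buffer) to the α-chloro ketone F4. CBS reduction ((S)-Me-CBS oxazaborolidine, catecholborane, −78 °C) then sets C6 as R under catalyst control and returns 19.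

3. Step 9 (enyne cross-metathesis). The allyl group sits next to a hindered, halogenated ring, so conversion or Z:E ratio may be poor. Fallback setting out from 24 and coming back at 28: ozonolysis (O3, CH2Cl2, −78 °C; PPh3) gives the aldehyde F5. Peterson olefination with lithiated 1,3-bis(triisopropylsilyl)propyne (n-BuLi, THF, −78 °C; Corey–Yamamoto protocol) then gives the (Z)-silyl enyne 28 directly.

**Further compounds**
F1 | step 7 | (2R,4S,5S,7S,8S)-2-[(1R)-1-bromopropyl]-7-chloro-5-hydroxy-8-(prop-2-enyl)oxocan-4-yl acetate | CC[C@@H](Br)[C@H]1C[C@H](OC(C)=O)[C@@H](O)C[C@H](Cl)[C@H](CC=C)O1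
F2 | step 7 | (2R,4S,5S,7S,8S)-2-[(1R)-1-bromopropyl]-7-chloro-4-hydroxy-8-(prop-2-enyl)oxocan-5-yl acetate | CC[C@@H](Br)[C@H]1C[C@H](O)[C@@H](OC(C)=O)C[C@H](Cl)[C@H](CC=C)O1
F3 | step 6 | (2R,3S,5R)-5-[(1R)-1-bromopropyl]-2-[(2S,3S)-2-chloro-3-hydroxyhex-5-enyl]oxolan-3-yl acetate | CC[C@@H](Br)[C@H]1C[C@H](OC(C)=O)[C@@H](C[C@H](Cl)[C@@H](O)CC=C)O1
F4 | step 6 | (2R,3S,5R)-5-[(1R)-1-bromopropyl]-2-[(2S)-2-chloro-3-oxohex-5-enyl]oxolan-3-yl acetate | CC[C@@H](Br)[C@H]1C[C@H](OC(C)=O)[C@@H](C[C@H](Cl)C(=O)CC=C)O1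
F5 | step 9 | (2R,4S,5S,7S,8S)-2-[(1R)-1-bromopropyl]-5,7-dichloro-8-(2-oxoethyl)oxocan-4-yl acetate | CC[C@@H](Br)[C@H]1C[C@H](OC(C)=O)[C@@H](Cl)C[C@H](Cl)[C@H](CC=O)O1
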